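**Retrosynthetic overview**
1. The ester groups go on last; the trans-fused α-methylene lactone (second ring) is closed late from the C-7a hydroxyl onto an α-methylene aldehyde arm at C-3a (Mannich methylenation, then lactol oxidation).
2. The C-4 acetate comes from face-selective reduction of a 2,3-disubstituted cyclohexenone; this carbocycle (first ring) is closed by an intramolecular Horner–Wadsworth–Emmons reaction that makes C5=C6.
3. The β-ketophosphonate comes from adding an enantiopure side-chain phosphonate (C-5, C-1′ to C-4′; Evans allylation) to a C-4 aldehyde.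
4. Key bond C3a–C7a: intermolecular Evans syn-aldol between (S)-4-benzyl-3-(pent-4-enoyl)oxazolidinone and (R)-4-PMBO-3-TESO-butanal (from (S)-glycidol); it sets both ring-fusion stereocentres.
5. Ring order: cyclohexene (step 19), then lactone (steps 24–25).

Assumption: the SMILES is read as the (3aS,4S,7aR)-lactone (trans ring fusion, 4-OAc cis to the C3a–C3 bond) with a (2S)-5-hydroxypentan-2-yl group; C-2 … C-7a, C-1′ … C-4′ and C-6′ (the CH2O carbon on C-6) below are the target's benzofuranone locants.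

**Route**

Step 1
Reactants: 1 (4R)-4-benzyl-3-propanoyl-1,3-oxazolidin-2-one; 2 3-iodoprop-1-ene (allyl iodide)
Product: 4 (4R)-4-benzyl-3-[(2S)-2-methylpent-4-enoyl]-1,3-oxazolidin-2-one, via sodium Z-enolate 3 (not isolated)
Conditions: NaN(SiMe3)2, THF, −78 °C; then 2, −78 → −45 °C
Reagents that add atoms: none
Why: Evans asymmetric alkylation; the chelated Z-enolate is allylated on the face opposite the benzyl group, which sets the (S) methyl-bearing stereocentre C-1′.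

Step 2
Reactants: 4 (4R)-4-benzyl-3-[(2S)-2-methylpent-4-enoyl]-1,3-oxazolidin-2-one
Product: 5 (2S)-2-methylpent-4-en-1-ol
Conditions: LiBH4, H2O (1.1 equiv), Et2O, 0 °C
Reagents that add atoms: none
Why: Reductive cleavage of the imide by borohydride gives the primary alcohol without epimerising the α-centre and returns the auxiliary.

Step 3
Reactants: 5 (2S)-2-methylpent-4-en-1-ol
Product: 6 (4S)-5-iodo-4-methylpent-1-ene
Conditions: I2, PPh3, imidazole, CH2Cl2, 0 °C → rt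
Reagents that add atoms: iodine, II
Why: Appel-type iodination; SN2 displacement at the primary carbon leaves the adjacent stereocentre untouched.

Step 4
Reactants: 6 (4S)-5-iodo-4-methylpent-1-ene
Product: 7 diethyl [(2S)-2-methylpent-4-en-1-yl]phosphonate
Conditions: P(OEt)3 (neat, excess), 150 °C, sealed tube
Reagents that add atoms: triethyl phosphite, CCOP(OCC)OCC
Why: Michaelis–Arbuzov reaction of a primary iodide installs the phosphonate that later activates C-5.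

Step 5
Reactants: 7 diethyl [(2S)-2-methylpent-4-en-1-yl]phosphonate
Product: 9 diethyl [(2S)-5-hydroxy-2-methylpentyl]phosphonate, via B-alkyl-9-borabicyclononane 8 (not isolated)
Conditions: 9-BBN, THF, 0 °C → rt; then NaOH, 30 % H2O2, 0 °C
Reagents that add atoms: hydrogen peroxide, OO
Why: Anti-Markovnikov hydroboration–oxidation of the terminal alkene gives the primary C-4′ alcohol.

Step 6
Reactants: 9 diethyl [(2S)-5-hydroxy-2-methylpentyl]phosphonate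
Product: 10 diethyl [(2S)-5-{[tert-butyl(diphenyl)silyl]oxy}-2-methylpentyl]phosphonate
Conditions: TBDPSCl, imidazole, DMF, rt
Reagents that add atoms: tert-butyl(chloro)diphenylsilane, CC(C)(C)[Si](Cl)(c1ccccc1)c1ccccc1
Why: Silylation gives a robust primary silyl ether that survives until the last step.

Step 7
Reactants: 11 (2S)-oxiran-2-ylmethanol ((S)-glycidol)
Product: 13 (2R)-2-{[(4-methoxybenzyl)oxy]methyl}oxirane, via sodium alkoxide 12 (not isolated)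
Conditions: NaH, THF/DMF, 0 °C; then PMBCl, n-Bu4NI (cat.), 0 °C → rt
Reagents that add atoms: 4-methoxybenzyl chloride, COc1ccc(CCl)cc1
Why: Williamson etherification; no bond to the stereocentre is broken (the descriptor changes only through CIP priorities).

Step 8
Reactants: 13 (2R)-2-{[(4-methoxybenzyl)oxy]methyl}oxirane; 14 vinylmagnesium bromide
Product: 15 (2R)-1-[(4-methoxybenzyl)oxy]pent-4-en-2-ol
Conditions: CuI (10 mol %), THF, −40 → −20 °C; aq. NH4Cl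
Reagents that add atoms: none
Why: Copper-catalysed Grignard opening of the epoxide at its unsubstituted carbon; the vinyl CH becomes C-7a.

Step 9
Reactants: 15 (2R)-1-[(4-methoxybenzyl)oxy]pent-4-en-2-ol
Product: 16 triethyl{[(2R)-1-[(4-methoxybenzyl)oxy]pent-4-en-2-yl]oxy}silane
Conditions: TESCl, imidazole, CH2Cl2, 0 °C
Reagents that add atoms: chlorotriethylsilane, CC[Si](Cl)(CC)CC
Why: Silylation masks the future C-6 carbonyl oxygen with the most labile silyl group of the route.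

Step 10
Reactants: 16 triethyl{[(2R)-1-[(4-methoxybenzyl)oxy]pent-4-en-2-yl]oxy}silane
Product: 18 (3R)-4-[(4-methoxybenzyl)oxy]-3-[(triethylsilyl)oxy]butanal, via vicinal diol 17 (not isolated)
Conditions: OsO4 (2 mol %), NaIO4, 2,6-lutidine, 1,4-dioxane/H2O (3:1), rt
Reagents that add atoms: osmium tetroxide, O=[Os](=O)(=O)=O; sodium periodate (reoxidant and cleaving agent), [Na+].[O-]I(=O)(=O)=O
Why: Lemieux–Johnson oxidative cleavage (dihydroxylation, then periodate glycol cleavage) gives the aldehyde without ozone, which would attack the PMB ether.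

Step 11
Reactants: 19 (4S)-4-benzyl-1,3-oxazolidin-2-one; 20 pent-4-enoyl chloride
Product: 22 (4S)-4-benzyl-3-(pent-4-enoyl)-1,3-oxazolidin-2-one, via lithium oxazolidinonide 21 (not isolated)
Conditions: n-BuLi, THF, −78 °C; then 20, −78 → 0 °C
Reagents that add atoms: none
Why: N-acylation of the lithiated auxiliary; the allyl terminus is the masked C-2/C-3 lactone arm.

Step 12
Reactants: 22 (4S)-4-benzyl-3-(pent-4-enoyl)-1,3-oxazolidin-2-one; 18 (3R)-4-[(4-methoxybenzyl)oxy]-3-[(triethylsilyl)oxy]butanal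
Product: 24 (4S)-4-benzyl-3-[(2S,3R,5R)-3-hydroxy-6-[(4-methoxybenzyl)oxy]-2-(prop-2-en-1-yl)-5-[(triethylsilyl)oxy]hexanoyl]-1,3-oxazolidin-2-one, via dibutylboron Z-enolate 23 (not isolated)
Conditions: n-Bu2BOTf, i-Pr2NEt, CH2Cl2, −78 → 0 °C; then 18, −78 → 0 °C; pH 7 buffer, MeOH, 30 % H2O2, 0 °C
Reagents that add atoms: none
Why: Evans boron syn-aldol reaction through a Zimmerman–Traxler chair; the (S)-benzyl auxiliary fixes the face, so the new C3a–C7a bond carries C-3a (2S) and C-7a (3R) in the syn relationship that becomes the trans ring fusion.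

Step 13
Reactants: 24 (the aldol adduct)
Product: 25 (4S)-4-benzyl-3-[(2S,3R,5R)-3-{[tert-butyl(dimethyl)silyl]oxy}-6-[(4-methoxybenzyl)oxy]-2-(prop-2-en-1-yl)-5-[(triethylsilyl)oxy]hexanoyl]-1,3-oxazolidin-2-one
Conditions: TBSOTf, 2,6-lutidine, CH2Cl2, −78 → 0 °C
Reagents that add atoms: tert-butyldimethylsilyl trifluoromethanesulfonate, CC(C)(C)[Si](C)(C)OS(=O)(=O)C(F)(F)F
Why: Silylation of the C-7a hydroxyl blocks retro-aldol cleavage and gives a group that outlasts the triethylsilyl ether.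

Step 14
Reactants: 25 (the silylated imide)
Product: 26 (2R,3R,5R)-3-{[tert-butyl(dimethyl)silyl]oxy}-6-[(4-methoxybenzyl)oxy]-2-(prop-2-en-1-yl)-5-[(triethylsilyl)oxy]hexan-1-ol
Conditions: LiBH4, MeOH (1.5 equiv), THF, 0 °C
Reagents that add atoms: none
Why: Reductive removal of the auxiliary gives the C-4 primary alcohol without epimerising C-3a (the descriptor change is a CIP effect only).

Step 15
Reactants: 26 (the primary alcohol)
Product: 27 (2S,3R,5R)-3-{[tert-butyl(dimethyl)silyl]oxy}-6-[(4-methoxybenzyl)oxy]-2-(prop-2-en-1-yl)-5-[(triethylsilyl)oxy]hexanal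
Conditions: Dess–Martin periodinane, pyridine, CH2Cl2, 0 °C → rt; used crude
Reagents that add atoms: none
Why: Dess–Martin oxidation under buffered, non-basic conditions gives the α-branched aldehyde without epimerisation.

Step 16
Reactants: 10 diethyl [(2S)-5-{[tert-butyl(diphenyl)silyl]oxy}-2-methylpentyl]phosphonate; 27 (the C-4 aldehyde)
Product: 29 diethyl [(4S,7R,8R,10R)-8-{[tert-butyl(dimethyl)silyl]oxy}-1-{[tert-butyl(diphenyl)silyl]oxy}-6-hydroxy-11-[(4-methoxybenzyl)oxy]-4-methyl-7-(prop-2-en-1-yl)-10-[(triethylsilyl)oxy]undecan-5-yl]phosphonate (C-5/C-6 epimers), via lithiated phosphonate 28 (not isolated)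
Conditions: 10, n-BuLi, THF, −78 °C; then 27, −78 °C; AcOH quench at −78 °C
Reagents that add atoms: none
Why: 1,2-Addition of the α-lithio phosphonate to the aldehyde forms the C4–C5 bond; both new centres are removed later, and the cold quench prevents silyl migration.

Step 17
Reactants: 29 (the β-hydroxy phosphonate)
Product: 30 diethyl [(4S,7R,8R,10R)-8-{[tert-butyl(dimethyl)silyl]oxy}-1-{[tert-butyl(diphenyl)silyl]oxy}-6,10-dihydroxy-11-[(4-methoxybenzyl)oxy]-4-methyl-7-(prop-2-en-1-yl)undecan-5-yl]phosphonate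
Conditions: PPTS (cat.), MeOH/CH2Cl2 (1:1), 0 °C
Reagents that add atoms: none
Why: Mild acid methanolysis removes the triethylsilyl ether far faster than the secondary TBS or primary TBDPS ethers.

Step 18
Reactants: 30 (the diol)
Product: 31 diethyl [(4S,7S,8R)-8-{[tert-butyl(dimethyl)silyl]oxy}-1-{[tert-butyl(diphenyl)silyl]oxy}-11-[(4-methoxybenzyl)oxy]-4-methyl-6,10-dioxo-7-(prop-2-en-1-yl)undecan-5-yl]phosphonate (C-5 epimers)
Conditions: Dess–Martin periodinane (3 equiv), pyridine, CH2Cl2, rt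
Reagents that add atoms: none
Why: Double Dess–Martin oxidation gives the β-ketophosphonate (C-4) and the C-6 ketone in one operation.

Step 19
Reactants: 31 (the diketo phosphonate)
Product: 33 (5R,6S)-5-{[tert-butyl(dimethyl)silyl]oxy}-2-[(2S)-5-{[tert-butyl(diphenyl)silyl]oxy}pentan-2-yl]-3-{[(4-methoxybenzyl)oxy]methyl}-6-(prop-2-en-1-yl)cyclohex-2-en-1-one, via sodium phosphonate enolate 32 (not isolated)
Conditions: NaH (1.05 equiv), THF, 0 → 50 °C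
Reagents that add atoms: none
Why: Intramolecular Horner–Wadsworth–Emmons olefination; the C-5 carbanion attacks the C-6 ketone and loss of diethyl phosphate closes the six-membered ring with C5=C6 fixed in position, the trans allyl/OTBS pair being the diequatorial arrangement.

Step 20
Reactants: 33 (the cyclohexenone)
Product: 34 (1S,5R,6R)-5-{[tert-butyl(dimethyl)silyl]oxy}-2-[(2S)-5-{[tert-butyl(diphenyl)silyl]oxy}pentan-2-yl]-3-{[(4-methoxybenzyl)oxy]methyl}-6-(prop-2-en-1-yl)cyclohex-2-en-1-ol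
Conditions: LiBH(s-Bu)3 (L-Selectride), THF, −78 °C; H2O
Reagents that add atoms: none
Why: Diastereoselective 1,2-reduction with a bulky trialkylborohydride; equatorial hydride delivery, reinforced by A(1,2) strain from the C-5 side chain, gives the pseudoaxial alcohol cis to the allyl arm, setting C-4 (S).

Step 21
Reactants: 34 (the allylic alcohol)
Product: 35 (1S,5R,6R)-5-{[tert-butyl(dimethyl)silyl]oxy}-2-[(2S)-5-{[tert-butyl(diphenyl)silyl]oxy}pentan-2-yl]-3-{[(4-methoxybenzyl)oxy]methyl}-6-(prop-2-en-1-yl)cyclohex-2-en-1-yl acetate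
Conditions: Ac2O, Et3N, DMAP (cat.), CH2Cl2, rt
Reagents that add atoms: acetic anhydride, CC(=O)OC(C)=O
Why: DMAP-catalysed acetylation installs the C-4 acetate before any C-2 carbonyl exists, so lactonisation onto O-4 is excluded.

Step 22
Reactants: 35 (the allyl acetate)
Product: 37 (1S,5R,6R)-5-{[tert-butyl(dimethyl)silyl]oxy}-2-[(2S)-5-{[tert-butyl(diphenyl)silyl]oxy}pentan-2-yl]-3-{[(4-methoxybenzyl)oxy]methyl}-6-(2-oxoethyl)cyclohex-2-en-1-yl acetate, via vicinal diol 36 (not isolated)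
Conditions: OsO4 (2 mol %), NaIO4, 2,6-lutidine, 1,4-dioxane/H2O (3:1), 0 °C → rt
Reagents that add atoms: osmium tetroxide, O=[Os](=O)(=O)=O; sodium periodate (reoxidant and cleaving agent), [Na+].[O-]I(=O)(=O)=O
Why: Lemieux–Johnson cleavage; the monosubstituted alkene is dihydroxylated much faster than the hindered tetrasubstituted ring alkene, unmasking the C-2 aldehyde.

Step 23
Reactants: 37 (the aldehyde)
Product: 39 (1S,5R,6R)-5-{[tert-butyl(dimethyl)silyl]oxy}-2-[(2S)-5-{[tert-butyl(diphenyl)silyl]oxy}pentan-2-yl]-3-{[(4-methoxybenzyl)oxy]methyl}-6-(3-oxoprop-1-en-2-yl)cyclohex-2-en-1-yl acetate, via Mannich base 38 (not isolated)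
Conditions: Me2N=CH2+ I− (Eschenmoser's salt), Et3N, CH2Cl2, rt
Reagents that add atoms: N,N-dimethylmethyleneiminium iodide, C=[N+](C)C.[I-]
Why: Mannich reaction of the aldehyde enol with the iminium salt followed by β-elimination of dimethylamine installs the exocyclic methylene at C-3 without strong base, so the acetate survives.

Step 24
Reactants: 39 (the α-methylene aldehyde)
Product: 41 (3aS,4S,7aR)-5-[(2S)-5-{[tert-butyl(diphenyl)silyl]oxy}pentan-2-yl]-2-hydroxy-6-{[(4-methoxybenzyl)oxy]methyl}-3-methylidene-2,3,3a,4,7,7a-hexahydro-1-benzofuran-4-yl acetate (C-2 anomers), via hydroxy enal 40 (not isolated)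
Conditions: HF·pyridine, pyridine, THF, 0 °C → rt
Reagents that add atoms: none
Why: Buffered fluoride desilylation frees the secondary C-7a hydroxyl (the primary TBDPS ether is much slower), and the γ-hydroxy aldehyde closes by 5-exo hemiacetalisation to the trans-fused lactol.

Step 25
Reactants: 41 (the lactol)
Product: 42 (3aS,4S,7aR)-5-[(2S)-5-{[tert-butyl(diphenyl)silyl]oxy}pentan-2-yl]-6-{[(4-methoxybenzyl)oxy]methyl}-3-methylidene-2-oxo-2,3,3a,4,7,7a-hexahydro-1-benzofuran-4-yl acetate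
Conditions: TEMPO (10 mol %), PhI(OAc)2, CH2Cl2, rt
Reagents that add atoms: none
Why: Oxoammonium (TEMPO) oxidation of the lactol gives the α-methylene-γ-butyrolactone under neutral conditions that leave the acetate, PMB ether and alkenes intact.

Step 26
Reactants: 42 (the PMB-protected lactone)
Product: 43 (3aS,4S,7aR)-5-[(2S)-5-{[tert-butyl(diphenyl)silyl]oxy}pentan-2-yl]-6-(hydroxymethyl)-3-methylidene-2-oxo-2,3,3a,4,7,7a-hexahydro-1-benzofuran-4-yl acetate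
Conditions: DDQ (1.2 equiv), CH2Cl2/pH 7 buffer (10:1), 0 °C
Reagents that add atoms: none
Why: Oxidative PMB-ether cleavage by DDQ is orthogonal to the silyl ether, the esters and the Michael acceptor.

Step 27
Reactants: 43 (the primary allylic alcohol)
Product: 44 [(3aS,4S,7aR)-4-(acetyloxy)-5-[(2S)-5-{[tert-butyl(diphenyl)silyl]oxy}pentan-2-yl]-3-methylidene-2-oxo-2,3,3a,4,7,7a-hexahydro-1-benzofuran-6-yl]methyl 2-methylprop-2-enoate
Conditions: methacryloyl chloride, Et3N, DMAP (cat.), CH2Cl2, 0 °C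
Reagents that add atoms: methacryloyl chloride, C=C(C)C(=O)Cl
Why: Acylation of the only free hydroxyl installs the methacrylate.

Step 28
Reactants: 44 (the silyl-protected target)
Product: 45 [(3aS,4S,7aR)-4-(acetyloxy)-5-[(2S)-5-hydroxypentan-2-yl]-3-methylidene-2-oxo-2,3,3a,4,7,7a-hexahydro-1-benzofuran-6-yl]methyl 2-methylprop-2-enoate (CNP0114085.1)
Conditions: HF·pyridine, THF, 0 °C → rt
Reagents that add atoms: none
Why: Acidic fluoride desilylation frees the side-chain primary alcohol without acyl migration or ester cleavage.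

**Compound list**

1 | (4R)-4-benzyl-3-propanoyl-1,3-oxazolidin-2-one | CCC(=O)N1[C@H](Cc2ccccc2)COC1=O | starting material
2 | 3-iodoprop-1-ene (allyl iodide) | C=CCI | starting material
3 | sodium (1Z)-1-[(4R)-4-benzyl-2-oxo-1,3-oxazolidin-3-yl]prop-1-en-1-olate | C/C=C(\[O-])N1[C@H](Cc2ccccc2)COC1=O.[Na+] | intermediate
4 | (4R)-4-benzyl-3-[(2S)-2-methylpent-4-enoyl]-1,3-oxazolidin-2-one | C=CC[C@H](C)C(=O)N1[C@H](Cc2ccccc2)COC1=O | intermediate
5 | (2S)-2-methylpent-4-en-1-ol | C=CC[C@H](C)CO | intermediate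
6 | (4S)-5-iodo-4-methylpent-1-ene | C=CC[C@H](C)CI | intermediate
7 | diethyl [(2S)-2-methylpent-4-en-1-yl]phosphonate | C=CC[C@H](C)CP(=O)(OCC)OCC | intermediate
8 | diethyl [(2S)-5-(9-borabicyclo[3.3.1]nonan-9-yl)-2-methylpentyl]phosphonate | CCOP(=O)(OCC)C[C@@H](C)CCCB1C2CCCC1CCC2 | intermediate
9 | diethyl [(2S)-5-hydroxy-2-methylpentyl]phosphonate | CCOP(=O)(OCC)C[C@@H](C)CCCO | intermediate
10 | diethyl [(2S)-5-{[tert-butyl(diphenyl)silyl]oxy}-2-methylpentyl]phosphonate | CCOP(=O)(OCC)C[C@@H](C)CCCO[Si](c1ccccc1)(c1ccccc1)C(C)(C)C | intermediate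
11 | (2S)-oxiran-2-ylmethanol ((S)-glycidol) | OC[C@H]1CO1 | starting material
12 | sodium (2S)-oxiran-2-ylmethanolate | [Na+].[O-]C[C@H]1CO1 | intermediate
13 | (2R)-2-{[(4-methoxybenzyl)oxy]methyl}oxirane | COc1ccc(COC[C@H]2CO2)cc1 | intermediate
14 | vinylmagnesium bromide | C=C[Mg]Br | starting material
15 | (2R)-1-[(4-methoxybenzyl)oxy]pent-4-en-2-ol | COc1ccc(COC[C@H](O)CC=C)cc1 | intermediate
16 | triethyl{[(2R)-1-[(4-methoxybenzyl)oxy]pent-4-en-2-yl]oxy}silane | COc1ccc(COC[C@H](O[Si](CC)(CC)CC)CC=C)cc1 | intermediate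
17 | (4R)-5-[(4-methoxybenzyl)oxy]-4-[(triethylsilyl)oxy]pentane-1,2-diol (C-2 epimers) | COc1ccc(COC[C@H](O[Si](CC)(CC)CC)CC(O)CO)cc1 | intermediate
18 | (3R)-4-[(4-methoxybenzyl)oxy]-3-[(triethylsilyl)oxy]butanal | COc1ccc(COC[C@H](O[Si](CC)(CC)CC)CC=O)cc1 | intermediate
19 | (4S)-4-benzyl-1,3-oxazolidin-2-one | O=C1N[C@@H](Cc2ccccc2)CO1 | starting material
20 | pent-4-enoyl chloride | C=CCCC(=O)Cl | starting material
21 | lithium (4S)-4-benzyl-2-oxo-1,3-oxazolidin-3-ide | [Li+].O=C1[N-][C@@H](Cc2ccccc2)CO1 | intermediate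
22 | (4S)-4-benzyl-3-(pent-4-enoyl)-1,3-oxazolidin-2-one | C=CCCC(=O)N1[C@@H](Cc2ccccc2)COC1=O | intermediate
23 | (4S)-4-benzyl-3-{(1Z)-1-[(dibutylboranyl)oxy]penta-1,4-dien-1-yl}-1,3-oxazolidin-2-one | C=CC/C=C(\OB(CCCC)CCCC)N1[C@@H](Cc2ccccc2)COC1=O | intermediate
24 | (4S)-4-benzyl-3-[(2S,3R,5R)-3-hydroxy-6-[(4-methoxybenzyl)oxy]-2-(prop-2-en-1-yl)-5-[(triethylsilyl)oxy]hexanoyl]-1,3-oxazolidin-2-one | O=C(N1[C@@H](Cc2ccccc2)COC1=O)[C@@H](CC=C)[C@H](O)C[C@@H](O[Si](CC)(CC)CC)COCc1ccc(OC)cc1 | intermediate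
25 | (4S)-4-benzyl-3-[(2S,3R,5R)-3-{[tert-butyl(dimethyl)silyl]oxy}-6-[(4-methoxybenzyl)oxy]-2-(prop-2-en-1-yl)-5-[(triethylsilyl)oxy]hexanoyl]-1,3-oxazolidin-2-one | O=C(N1[C@@H](Cc2ccccc2)COC1=O)[C@@H](CC=C)[C@H](O[Si](C)(C)C(C)(C)C)C[C@@H](O[Si](CC)(CC)CC)COCc1ccc(OC)cc1 | intermediate
26 | (2R,3R,5R)-3-{[tert-butyl(dimethyl)silyl]oxy}-6-[(4-methoxybenzyl)oxy]-2-(prop-2-en-1-yl)-5-[(triethylsilyl)oxy]hexan-1-ol | OC[C@@H](CC=C)[C@H](O[Si](C)(C)C(C)(C)C)C[C@@H](O[Si](CC)(CC)CC)COCc1ccc(OC)cc1 | intermediate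
27 | (2S,3R,5R)-3-{[tert-butyl(dimethyl)silyl]oxy}-6-[(4-methoxybenzyl)oxy]-2-(prop-2-en-1-yl)-5-[(triethylsilyl)oxy]hexanal | O=C[C@@H](CC=C)[C@H](O[Si](C)(C)C(C)(C)C)C[C@@H](O[Si](CC)(CC)CC)COCc1ccc(OC)cc1 | intermediate
28 | diethyl [(2S)-5-{[tert-butyl(diphenyl)silyl]oxy}-1-lithio-2-methylpentyl]phosphonate | [Li]C(P(=O)(OCC)OCC)[C@@H](C)CCCO[Si](c1ccccc1)(c1ccccc1)C(C)(C)C | intermediate
29 | diethyl [(4S,7R,8R,10R)-8-{[tert-butyl(dimethyl)silyl]oxy}-1-{[tert-butyl(diphenyl)silyl]oxy}-6-hydroxy-11-[(4-methoxybenzyl)oxy]-4-methyl-7-(prop-2-en-1-yl)-10-[(triethylsilyl)oxy]undecan-5-yl]phosphonate (C-5/C-6 epimers) | CCOP(=O)(OCC)C(C(O)[C@@H](CC=C)[C@H](O[Si](C)(C)C(C)(C)C)C[C@@H](O[Si](CC)(CC)CC)COCc1ccc(OC)cc1)[C@@H](C)CCCO[Si](c1ccccc1)(c1ccccc1)C(C)(C)C | intermediate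
30 | diethyl [(4S,7R,8R,10R)-8-{[tert-butyl(dimethyl)silyl]oxy}-1-{[tert-butyl(diphenyl)silyl]oxy}-6,10-dihydroxy-11-[(4-methoxybenzyl)oxy]-4-methyl-7-(prop-2-en-1-yl)undecan-5-yl]phosphonate (C-5/C-6 epimers) | CCOP(=O)(OCC)C(C(O)[C@@H](CC=C)[C@H](O[Si](C)(C)C(C)(C)C)C[C@@H](O)COCc1ccc(OC)cc1)[C@@H](C)CCCO[Si](c1ccccc1)(c1ccccc1)C(C)(C)C | intermediate
31 | diethyl [(4S,7S,8R)-8-{[tert-butyl(dimethyl)silyl]oxy}-1-{[tert-butyl(diphenyl)silyl]oxy}-11-[(4-methoxybenzyl)oxy]-4-methyl-6,10-dioxo-7-(prop-2-en-1-yl)undecan-5-yl]phosphonate (C-5 epimers) | CCOP(=O)(OCC)C(C(=O)[C@@H](CC=C)[C@H](O[Si](C)(C)C(C)(C)C)CC(=O)COCc1ccc(OC)cc1)[C@@H](C)CCCO[Si](c1ccccc1)(c1ccccc1)C(C)(C)C | intermediate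
32 | sodium enolate of 31 (phosphonate-stabilised, C-5/C-6 of the undecane chain) | [Na+].CCOP(=O)(OCC)C(=C([O-])[C@@H](CC=C)[C@H](O[Si](C)(C)C(C)(C)C)CC(=O)COCc1ccc(OC)cc1)[C@@H](C)CCCO[Si](c1ccccc1)(c1ccccc1)C(C)(C)C | intermediate
33 | (5R,6S)-5-{[tert-butyl(dimethyl)silyl]oxy}-2-[(2S)-5-{[tert-butyl(diphenyl)silyl]oxy}pentan-2-yl]-3-{[(4-methoxybenzyl)oxy]methyl}-6-(prop-2-en-1-yl)cyclohex-2-en-1-one | O=C1C([C@@H](C)CCCO[Si](c2ccccc2)(c2ccccc2)C(C)(C)C)=C(COCc2ccc(OC)cc2)C[C@@H](O[Si](C)(C)C(C)(C)C)[C@@H]1CC=C | intermediate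
34 | (1S,5R,6R)-5-{[tert-butyl(dimethyl)silyl]oxy}-2-[(2S)-5-{[tert-butyl(diphenyl)silyl]oxy}pentan-2-yl]-3-{[(4-methoxybenzyl)oxy]methyl}-6-(prop-2-en-1-yl)cyclohex-2-en-1-ol | O[C@@H]1C([C@@H](C)CCCO[Si](c2ccccc2)(c2ccccc2)C(C)(C)C)=C(COCc2ccc(OC)cc2)C[C@@H](O[Si](C)(C)C(C)(C)C)[C@@H]1CC=C | intermediate
35 | (1S,5R,6R)-5-{[tert-butyl(dimethyl)silyl]oxy}-2-[(2S)-5-{[tert-butyl(diphenyl)silyl]oxy}pentan-2-yl]-3-{[(4-methoxybenzyl)oxy]methyl}-6-(prop-2-en-1-yl)cyclohex-2-en-1-yl acetate | CC(=O)O[C@@H]1C([C@@H](C)CCCO[Si](c2ccccc2)(c2ccccc2)C(C)(C)C)=C(COCc2ccc(OC)cc2)C[C@@H](O[Si](C)(C)C(C)(C)C)[C@@H]1CC=C | intermediate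
36 | (1S,5R,6R)-5-{[tert-butyl(dimethyl)silyl]oxy}-2-[(2S)-5-{[tert-butyl(diphenyl)silyl]oxy}pentan-2-yl]-6-(2,3-dihydroxypropyl)-3-{[(4-methoxybenzyl)oxy]methyl}cyclohex-2-en-1-yl acetate (diol epimers) | CC(=O)O[C@@H]1C([C@@H](C)CCCO[Si](c2ccccc2)(c2ccccc2)C(C)(C)C)=C(COCc2ccc(OC)cc2)C[C@@H](O[Si](C)(C)C(C)(C)C)[C@@H]1CC(O)CO | intermediate
37 | (1S,5R,6R)-5-{[tert-butyl(dimethyl)silyl]oxy}-2-[(2S)-5-{[tert-butyl(diphenyl)silyl]oxy}pentan-2-yl]-3-{[(4-methoxybenzyl)oxy]methyl}-6-(2-oxoethyl)cyclohex-2-en-1-yl acetate | CC(=O)O[C@@H]1C([C@@H](C)CCCO[Si](c2ccccc2)(c2ccccc2)C(C)(C)C)=C(COCc2ccc(OC)cc2)C[C@@H](O[Si](C)(C)C(C)(C)C)[C@@H]1CC=O | intermediate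
38 | (1S,5R,6R)-5-{[tert-butyl(dimethyl)silyl]oxy}-2-[(2S)-5-{[tert-butyl(diphenyl)silyl]oxy}pentan-2-yl]-6-[1-(dimethylamino)-3-oxopropan-2-yl]-3-{[(4-methoxybenzyl)oxy]methyl}cyclohex-2-en-1-yl acetate (side-chain epimers) | CC(=O)O[C@@H]1C([C@@H](C)CCCO[Si](c2ccccc2)(c2ccccc2)C(C)(C)C)=C(COCc2ccc(OC)cc2)C[C@@H](O[Si](C)(C)C(C)(C)C)[C@@H]1C(CN(C)C)C=O | intermediate
39 | (1S,5R,6R)-5-{[tert-butyl(dimethyl)silyl]oxy}-2-[(2S)-5-{[tert-butyl(diphenyl)silyl]oxy}pentan-2-yl]-3-{[(4-methoxybenzyl)oxy]methyl}-6-(3-oxoprop-1-en-2-yl)cyclohex-2-en-1-yl acetate | CC(=O)O[C@@H]1C([C@@H](C)CCCO[Si](c2ccccc2)(c2ccccc2)C(C)(C)C)=C(COCc2ccc(OC)cc2)C[C@@H](O[Si](C)(C)C(C)(C)C)[C@@H]1C(=C)C=O | intermediate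
40 | (1S,5R,6S)-2-[(2S)-5-{[tert-butyl(diphenyl)silyl]oxy}pentan-2-yl]-5-hydroxy-3-{[(4-methoxybenzyl)oxy]methyl}-6-(3-oxoprop-1-en-2-yl)cyclohex-2-en-1-yl acetate | CC(=O)O[C@@H]1C([C@@H](C)CCCO[Si](c2ccccc2)(c2ccccc2)C(C)(C)C)=C(COCc2ccc(OC)cc2)C[C@@H](O)[C@@H]1C(=C)C=O | intermediate
41 | (3aS,4S,7aR)-5-[(2S)-5-{[tert-butyl(diphenyl)silyl]oxy}pentan-2-yl]-2-hydroxy-6-{[(4-methoxybenzyl)oxy]methyl}-3-methylidene-2,3,3a,4,7,7a-hexahydro-1-benzofuran-4-yl acetate (C-2 anomers) | COc1ccc(COCC2=C([C@@H](C)CCCO[Si](c3ccccc3)(c3ccccc3)C(C)(C)C)[C@@H](OC(C)=O)[C@H]3C(=C)C(O)O[C@@H]3C2)cc1 | intermediate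
42 | (3aS,4S,7aR)-5-[(2S)-5-{[tert-butyl(diphenyl)silyl]oxy}pentan-2-yl]-6-{[(4-methoxybenzyl)oxy]methyl}-3-methylidene-2-oxo-2,3,3a,4,7,7a-hexahydro-1-benzofuran-4-yl acetate | COc1ccc(COCC2=C([C@@H](C)CCCO[Si](c3ccccc3)(c3ccccc3)C(C)(C)C)[C@@H](OC(C)=O)[C@H]3C(=C)C(=O)O[C@@H]3C2)cc1 | intermediate
43 | (3aS,4S,7aR)-5-[(2S)-5-{[tert-butyl(diphenyl)silyl]oxy}pentan-2-yl]-6-(hydroxymethyl)-3-methylidene-2-oxo-2,3,3a,4,7,7a-hexahydro-1-benzofuran-4-yl acetate | OCC1=C([C@@H](C)CCCO[Si](c2ccccc2)(c2ccccc2)C(C)(C)C)[C@@H](OC(C)=O)[C@H]2C(=C)C(=O)O[C@@H]2C1 | intermediate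
44 | [(3aS,4S,7aR)-4-(acetyloxy)-5-[(2S)-5-{[tert-butyl(diphenyl)silyl]oxy}pentan-2-yl]-3-methylidene-2-oxo-2,3,3a,4,7,7a-hexahydro-1-benzofuran-6-yl]methyl 2-methylprop-2-enoate | C=C(C)C(=O)OCC1=C([C@@H](C)CCCO[Si](c2ccccc2)(c2ccccc2)C(C)(C)C)[C@@H](OC(C)=O)[C@H]2C(=C)C(=O)O[C@@H]2C1 | intermediate
45 | [(3aS,4S,7aR)-4-(acetyloxy)-5-[(2S)-5-hydroxypentan-2-yl]-3-methylidene-2-oxo-2,3,3a,4,7,7a-hexahydro-1-benzofuran-6-yl]methyl 2-methylprop-2-enoate | C=C(C)C(=O)OCC1=C([C@@H](C)CCCO)[C@@H](OC(C)=O)[C@H]2C(=C)C(=O)O[C@@H]2C1 | target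

**Totals and risks**

Total step count: 28. Longest linear sequence: 21 steps (from 11 through steps 7–10 and 12–28 to 45).

Most likely to fail, 1: step 19. The olefination must build a tetrasubstituted enone next to the branched side chain and may stall at the β-hydroxy phosphonate stage. The fallback sets out from iodide 6 and aldehyde 27 and comes back at enone 33, closing the ring by aldol cyclodehydration of a phosphorus-free diketone. Iodide 6 is hydroborated (9-BBN, then NaBO3·4H2O) to (4S)-5-iodo-4-methylpentan-1-ol F1 and silylated (TBDPSCl, imidazole) to tert-butyl{[(4S)-5-iodo-4-methylpentyl]oxy}diphenylsilane F2. Iodine–lithium exchange (t-BuLi, Et2O, −78 °C) gives [(2R)-5-{[tert-butyl(diphenyl)silyl]oxy}-2-methylpentyl]lithium F3, which adds to 27 to give the undecan-6-ol F4. PPTS in MeOH removes the triethylsilyl group to give the undecane-6,10-diol F5, and Dess–Martin periodinane gives the undecane-6,10-dione F6. KOt-Bu in t-BuOH at rt then closes F6 to 33 by attack of the C-5 methylene on the C-6 ketone and loss of water; a competing closure from the CH2OPMB carbon onto the C-4 ketone is possible and would have to be checked.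

Most likely to fail, 2: step 20. The facial selectivity of hydride delivery to the hindered enone is a prediction and could favour the C-4 epimer. The fallback sets out from enone 33 and comes back at acetate 35. Luche reduction (NaBH4, CeCl3·7H2O, MeOH, −78 °C; axial attack) gives the epimeric (1R,5R,6R)-cyclohex-2-en-1-ol F7. A Mitsunobu reaction with acetic acid (PPh3, DIAD, toluene, 0 °C → rt) inverts this centre and installs the acetate in one operation.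

Most likely to fail, 3: step 22. The oxidative cleavage must discriminate the terminal alkene from the electron-rich tetrasubstituted ring alkene. The fallback sets out from enone 33 and comes back at aldehyde 37, doing the cleavage while the ring alkene is still deactivated by the carbonyl. OsO4/NaIO4/2,6-lutidine on 33 gives the (5R,6S)-6-(2-oxoethyl)cyclohex-2-en-1-one F8. Selective acetalisation of the aldehyde (HC(OMe)3, PPTS, MeOH, 0 °C) gives the (5R,6S)-6-(2,2-dimethoxyethyl)cyclohex-2-en-1-one F9. LiBH(s-Bu)3 at −78 °C gives the (1S,5R,6R)-6-(2,2-dimethoxyethyl)cyclohex-2-en-1-ol F10, and Ac2O/Et3N/DMAP gives the (1S,5R,6R)-6-(2,2-dimethoxyethyl)cyclohex-2-en-1-yl acetate F11. LiBF4 in wet MeCN then unmasks the aldehyde to give 37.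

**Further compounds**

F1 | step 19 | (4S)-5-iodo-4-methylpentan-1-ol | OCCC[C@H](C)CI
F2 | step 19 | tert-butyl{[(4S)-5-iodo-4-methylpentyl]oxy}diphenylsilane | CC(C)(C)[Si](OCCC[C@H](C)CI)(c1ccccc1)c1ccccc1
F3 | step 19 | [(2R)-5-{[tert-butyl(diphenyl)silyl]oxy}-2-methylpentyl]lithium | [Li]C[C@@H](C)CCCO[Si](c1ccccc1)(c1ccccc1)C(C)(C)C
F4 | step 19 | (4S,7R,8R,10R)-8-{[tert-butyl(dimethyl)silyl]oxy}-1-{[tert-butyl(diphenyl)silyl]oxy}-11-[(4-methoxybenzyl)oxy]-4-methyl-7-(prop-2-en-1-yl)-10-[(triethylsilyl)oxy]undecan-6-ol (C-6 epimers) | OC(C[C@@H](C)CCCO[Si](c1ccccc1)(c1ccccc1)C(C)(C)C)[C@@H](CC=C)[C@H](O[Si](C)(C)C(C)(C)C)C[C@@H](O[Si](CC)(CC)CC)COCc1ccc(OC)cc1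
F5 | step 19 | (4S,7R,8R,10R)-8-{[tert-butyl(dimethyl)silyl]oxy}-1-{[tert-butyl(diphenyl)silyl]oxy}-11-[(4-methoxybenzyl)oxy]-4-methyl-7-(prop-2-en-1-yl)undecane-6,10-diol (C-6 epimers) | OC(C[C@@H](C)CCCO[Si](c1ccccc1)(c1ccccc1)C(C)(C)C)[C@@H](CC=C)[C@H](O[Si](C)(C)C(C)(C)C)C[C@@H](O)COCc1ccc(OC)cc1
F6 | step 19 | (4S,7S,8R)-8-{[tert-butyl(dimethyl)silyl]oxy}-1-{[tert-butyl(diphenyl)silyl]oxy}-11-[(4-methoxybenzyl)oxy]-4-methyl-7-(prop-2-en-1-yl)undecane-6,10-dione | O=C(C[C@@H](C)CCCO[Si](c1ccccc1)(c1ccccc1)C(C)(C)C)[C@@H](CC=C)[C@H](O[Si](C)(C)C(C)(C)C)CC(=O)COCc1ccc(OC)cc1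
F7 | step 20 | (1R,5R,6R)-5-{[tert-butyl(dimethyl)silyl]oxy}-2-[(2S)-5-{[tert-butyl(diphenyl)silyl]oxy}pentan-2-yl]-3-{[(4-methoxybenzyl)oxy]methyl}-6-(prop-2-en-1-yl)cyclohex-2-en-1-ol | O[C@H]1C([C@@H](C)CCCO[Si](c2ccccc2)(c2ccccc2)C(C)(C)C)=C(COCc2ccc(OC)cc2)C[C@@H](O[Si](C)(C)C(C)(C)C)[C@@H]1CC=C
F8 | step 22 | (5R,6S)-5-{[tert-butyl(dimethyl)silyl]oxy}-2-[(2S)-5-{[tert-butyl(diphenyl)silyl]oxy}pentan-2-yl]-3-{[(4-methoxybenzyl)oxy]methyl}-6-(2-oxoethyl)cyclohex-2-en-1-one | O=C1C([C@@H](C)CCCO[Si](c2ccccc2)(c2ccccc2)C(C)(C)C)=C(COCc2ccc(OC)cc2)C[C@@H](O[Si](C)(C)C(C)(C)C)[C@@H]1CC=O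
F9 | step 22 | (5R,6S)-5-{[tert-butyl(dimethyl)silyl]oxy}-2-[(2S)-5-{[tert-butyl(diphenyl)silyl]oxy}pentan-2-yl]-6-(2,2-dimethoxyethyl)-3-{[(4-methoxybenzyl)oxy]methyl}cyclohex-2-en-1-one | O=C1C([C@@H](C)CCCO[Si](c2ccccc2)(c2ccccc2)C(C)(C)C)=C(COCc2ccc(OC)cc2)C[C@@H](O[Si](C)(C)C(C)(C)C)[C@@H]1CC(OC)OC
F10 | step 22 | (1S,5R,6R)-5-{[tert-butyl(dimethyl)silyl]oxy}-2-[(2S)-5-{[tert-butyl(diphenyl)silyl]oxy}pentan-2-yl]-6-(2,2-dimethoxyethyl)-3-{[(4-methoxybenzyl)oxy]methyl}cyclohex-2-en-1-ol | O[C@@H]1C([C@@H](C)CCCO[Si](c2ccccc2)(c2ccccc2)C(C)(C)C)=C(COCc2ccc(OC)cc2)C[C@@H](O[Si](C)(C)C(C)(C)C)[C@@H]1CC(OC)OC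
F11 | step 22 | (1S,5R,6R)-5-{[tert-butyl(dimethyl)silyl]oxy}-2-[(2S)-5-{[tert-butyl(diphenyl)silyl]oxy}pentan-2-yl]-6-(2,2-dimethoxyethyl)-3-{[(4-methoxybenzyl)oxy]methyl}cyclohex-2-en-1-yl acetate | CC(=O)O[C@@H]1C([C@@H](C)CCCO[Si](c2ccccc2)(c2ccccc2)C(C)(C)C)=C(COCc2ccc(OC)cc2)C[C@@H](O[Si](C)(C)C(C)(C)C)[C@@H]1CC(OC)OC
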